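**Plan**

- With the quinone ring numbered C1(=O), C2(OMe), C3(H), C4(=O), C5(CH3), C6(henicosyl), the retrosynthesis cuts the O–CH3 bond at C2 first, then the ring bonds C5–C6 and C2–C3 together, and last the bond C6–C1.
- The double cut is possible because the ring is two 1,2-dicarbonyl halves: C3–C4(=O)–C5(CH3) is butane-2,3-dione with one methyl carbon in the ring, and C6–C1(=O)–C2(O) is a 2-oxo ester whose methylene carries the chain. Their oxidation levels add up to the hydroxyquinone after loss of water and an alcohol, so no oxidant is needed.
- Forward, the chain is joined to the oxalyl unit first (C6–C1, docosyl Grignard reagent plus diethyl oxalate). The only ring then arises in one [3+3] condensation with butane-2,3-dione, and O-methylation finishes the target.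
- The target has no stereocentre and no stereogenic double bond; the two sp3 centres formed transiently in the annulation are erased by dehydration.

Key step: step 2

Remark: the oxo ester is carried as its ethyl ester, because the alkoxy group is expelled in the ring closure and diethyl oxalate, a liquid, stays dissolved at −78 °C.

**Step 1**
Reactants: 1 1-bromodocosane; 2 diethyl oxalate
Product: 5 ethyl 2-oxotetracosanoate, via docosylmagnesium bromide 3 (not isolated), via magnesium hemiketal alkoxide 4 (not isolated)
Conditions: Mg, I2 (cat.), THF, 50 °C; warm solution added to (CO2Et)2 (3 equiv), THF, −78 °C; 1 M HCl, −78 to 0 °C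
Reagents that add atoms: none
Why: Grignard formation followed by inverse addition to excess oxalate diester at low temperature is the standard single acylation of an organomagnesium reagent, in which the chelated hemiketal alkoxide 4 should persist until the acid quench so that the ketone of 5 is never exposed to 3.

**Step 2**
Reactants: 5 ethyl 2-oxotetracosanoate; 6 butane-2,3-dione
Product: 11 3-henicosyl-5-hydroxy-2-methylcyclohexa-2,5-diene-1,4-dione, via lithium enolate 7 (not isolated), via lithium aldolate 8 (not isolated), via butenolide enolate 9 (not isolated), via sodium quinonolate 10 (not isolated)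
Conditions: LiN(SiMe3)2 (1.05 equiv), THF, −78 °C, slow addition of 5; then 6 (1.2 equiv), −78 °C; then NaOEt (3 equiv), EtOH, −78 °C to rt, then 50 °C, argon; 1 M HCl
Reagents that add atoms: none
Why: Proposed new method: the preformed lithium enolate 7 should add through its chain-bearing carbon (ring C6) to one carbonyl of the very electrophilic dione 6 (ring C5) to give aldolate 8, which lactonises on warming to the 3-oxidobutenolide 9 in equilibrium with the open ester; ethoxide then enolises the acetyl methyl group (ring C3), which acylates the ester or lactone carbonyl (ring C2), and vinylogous E1cB loss of hydroxide from C5 leaves the ring at the cyclohex-5-ene-1,2,4-trione level, which is the tautomer of the hydroxyquinone and is drained as its anion 10. The closest known reactions are the base-mediated self-condensation of butane-2,3-dione to 2,5-dimethyl-1,4-benzoquinone, the double Claisen self-condensation of 2-oxo esters to 3,6-dialkyl-2,5-dihydroxy-1,4-benzoquinones and the aldol-lactonisation of 2-oxo esters to 3-hydroxybutenolides, none of which is known as this crossed pair. The single carbocycle closes by a 6-(enolexo)-exo-trig Dieckmann-type acylation at C2 (from 9 the same bond forms by attack on the lactone carbonyl and C–O cleavage), and the mass balance is loss of one ethanol and one water with no change in overall oxidation level. No stereocentre survives, because the two sp3 centres of 8 at C5 and C6 become the tetrasubstituted ring alkene. The step needs crossed rather than self-condensation, which quantitative enolisation of 5 by inverse addition to LiN(SiMe3)2 at −78 °C before slow addition of the symmetrical dione should secure, and it needs acylation at C2 rather than aldol closure onto the C1 ketone, which the substrate secures because the most acidic C6–H keeps C1 masked as its enolate under ethoxide. Regiochemistry is fixed by connectivity since both methyl groups of 6 are equivalent, and formation of the vinylogous carboxylate 10, a far weaker base than ethoxide, makes the productive channel irreversible while stray aldol adducts can revert.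

**Step 3**
Reactants: 11 3-henicosyl-5-hydroxy-2-methylcyclohexa-2,5-diene-1,4-dione
Product: 12 3-henicosyl-5-methoxy-2-methylcyclohexa-2,5-diene-1,4-dione
Conditions: MeOH–THF (1:1), H2SO4 (cat.), reflux
Reagents that add atoms: methanol, CO
Why: Acid-catalysed addition–elimination of methanol at the hydroxyl-bearing carbon of the vinylogous carboxylic acid (a Fischer-type esterification, standard for 2-hydroxy-1,4-quinones) should give the methyl vinylogous ester and avoids the C-alkylation that the ambident quinonolate can show with alkylating agents.

**Compound list**

1 | 1-bromodocosane | CCCCCCCCCCCCCCCCCCCCCCBr | starting material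
2 | diethyl oxalate | CCOC(=O)C(=O)OCC | starting material
3 | docosylmagnesium bromide | CCCCCCCCCCCCCCCCCCCCCC[Mg]Br | intermediate (not isolated)
4 | bromomagnesium alkoxide of ethyl 2-ethoxy-2-hydroxytetracosanoate (hemiketal adduct) | CCCCCCCCCCCCCCCCCCCCCCC(OCC)(O[Mg]Br)C(=O)OCC | intermediate (not isolated)
5 | ethyl 2-oxotetracosanoate | CCCCCCCCCCCCCCCCCCCCCCC(=O)C(=O)OCC | intermediate
6 | butane-2,3-dione | CC(=O)C(C)=O | starting material
7 | lithium 1-ethoxy-1-oxotetracos-2-en-2-olate (enolate of 5; double-bond geometry not defined and of no consequence) | CCCCCCCCCCCCCCCCCCCCCC=C([O-])C(=O)OCC.[Li+] | intermediate (not isolated)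
8 | lithium alkoxide of ethyl 3-henicosyl-4-hydroxy-4-methyl-2,5-dioxohexanoate (racemic mixture of diastereomers) | CCCCCCCCCCCCCCCCCCCCCC(C(=O)C(=O)OCC)C(C)([O-])C(C)=O.[Li+] | intermediate (not isolated)
9 | lithium 5-acetyl-4-henicosyl-5-methyl-2-oxo-2,5-dihydrofuran-3-olate (racemic) | CCCCCCCCCCCCCCCCCCCCCC1=C([O-])C(=O)OC1(C)C(C)=O.[Li+] | intermediate (not isolated)
10 | sodium 5-henicosyl-4-methyl-3,6-dioxocyclohexa-1,4-dien-1-olate | CCCCCCCCCCCCCCCCCCCCCC1=C(C)C(=O)C=C([O-])C1=O.[Na+] | intermediate (not isolated)
11 | 3-henicosyl-5-hydroxy-2-methylcyclohexa-2,5-diene-1,4-dione | CCCCCCCCCCCCCCCCCCCCCC1=C(C)C(=O)C=C(O)C1=O | intermediate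
12 | 3-henicosyl-5-methoxy-2-methylcyclohexa-2,5-diene-1,4-dione | CCCCCCCCCCCCCCCCCCCCCC1=C(C)C(=O)C=C(OC)C1=O | target

**Step count**

Total steps: 3. Longest linear sequence: 3 steps, from 1 to 12.

**Steps most likely to fail**

Step 2. Self-condensation of either partner may outrun the crossed aldol, the aldol adduct may fragment by retro-aldol once ethoxide is added, or the sequence may stall at the butenolide stage because the acetyl enolate fails to acylate the lactone or ester carbonyl. The fallback uses known chemistry, builds the ring as a resorcinol in which the chain terminus is again a ring carbon, sets out from 1 and returns at 11. Kornblum oxidation of 1 (DMSO, NaHCO3, NaI cat., 130 °C) should give docosanal F1. Wittig olefination with 3-(triphenylphosphoranylidene)butan-2-one (toluene, reflux) should give (E)-3-methylpentacos-3-en-2-one F2. Michael addition of dimethyl malonate and Claisen ring closure in the same pot (NaOMe, MeOH, reflux) should give methyl 2-henicosyl-3-methyl-4,6-dioxocyclohexane-1-carboxylate F3. Bromination–dehydrobromination (Br2, DMF, 0 to 80 °C) should aromatise it to methyl 6-henicosyl-2,4-dihydroxy-5-methylbenzoate F4. Saponification and decarboxylation (aq. NaOH, reflux; then HCl) should give 5-henicosyl-4-methylbenzene-1,3-diol F5. Teuber oxidation with (KSO3)2NO (KH2PO4 buffer, acetone–water) at the only free position para to a hydroxyl should then give 11.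

Step 1. The Grignard reagent may add a second time to the first-formed keto group, Wurtz-type homocoupling may consume the bromide during magnesium insertion, and the waxy organometallic may precipitate in the cold. The fallback replaces acylation of an organometallic by alkylation of an acyl-anion equivalent, sets out from 1 and returns at 5. Ethyl 1,3-dithiane-2-carboxylate is deprotonated with NaH (DMF–toluene, 0 °C to rt) and alkylated with 1 to give ethyl 2-docosyl-1,3-dithiane-2-carboxylate F6. Oxidative hydrolysis with N-bromosuccinimide in aqueous acetone at 0 °C should then unmask 5.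

Step 3. The vinylogous esterification may stop at equilibrium with the poorly soluble waxy substrate, or the quinone may degrade on prolonged heating in acid. The fallback goes through the arene oxidation level, sets out from 11 and returns at 12. Reduction with Na2S2O4 (THF–water, argon) should give 6-henicosyl-5-methylbenzene-1,2,4-triol F7. Without isolation, all three hydroxyls are methylated (Me2SO4, K2CO3, acetone, reflux) to give 3-henicosyl-1,2,5-trimethoxy-4-methylbenzene F8. Oxidative demethylation with (NH4)2Ce(NO3)6 (MeCN–water, 0 °C) should remove the two para-related O-methyl groups and give 12.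

**Further compounds**

F1 | step 2 | docosanal | CCCCCCCCCCCCCCCCCCCCCC=O
F2 | step 2 | (E)-3-methylpentacos-3-en-2-one | CCCCCCCCCCCCCCCCCCCCC/C=C(\C)C(C)=O
F3 | step 2 | methyl 2-henicosyl-3-methyl-4,6-dioxocyclohexane-1-carboxylate (mixture of stereoisomers) | COC(=O)C1C(CCCCCCCCCCCCCCCCCCCCC)C(C)C(=O)CC1=O
F4 | step 2 | methyl 6-henicosyl-2,4-dihydroxy-5-methylbenzoate | COC(=O)c1c(O)cc(O)c(C)c1CCCCCCCCCCCCCCCCCCCCC
F5 | step 2 | 5-henicosyl-4-methylbenzene-1,3-diol | CCCCCCCCCCCCCCCCCCCCCc1cc(O)cc(O)c1C
F6 | step 1 | ethyl 2-docosyl-1,3-dithiane-2-carboxylate | CCCCCCCCCCCCCCCCCCCCCCC1(C(=O)OCC)SCCCS1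
F7 | step 3 | 6-henicosyl-5-methylbenzene-1,2,4-triol | CCCCCCCCCCCCCCCCCCCCCc1c(C)c(O)cc(O)c1O
F8 | step 3 | 3-henicosyl-1,2,5-trimethoxy-4-methylbenzene | CCCCCCCCCCCCCCCCCCCCCc1c(C)c(OC)cc(OC)c1OC
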